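**Plan**

1. Numbering used throughout: C1 = lactone carbonyl, C7 = ring O–CH, C8–C9–C10 = cyclopropane (C9 = CH2), C11 and C14 = carbinols, C22 = methyl.
2. Cuts: C12=C13 (Julia–Kocienski olefination, sulfone 25 + aldehyde 14); then, in one operation, the lactone O–C7 bond together with the cyclopropane bond C8–C10, back to the acyclic epoxy dienoate 8; 8 is cut at C9–C10 (Stille coupling) and C5–C6 (alkyne–allyl coupling).
3. Enabling feature: C7 is a cyclopropylcarbinyl carbon. It sits on the C8–C9–C10 ring whose C10 bears the C11 carbinol, so O–C7, C8–C10 and C11–OH all map onto one homoallylic epoxide (C10–C11 oxirane, C7=C8 alkene) with the C1 carboxyl in reach, as in the presumed biosynthesis of the cyclopropyl-lactone oxylipins.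
4. Forward: C1–C12 chain (steps 1–5); cyclopropane and eight-membered lactone formed together (step 6); C12 aldehyde (steps 7–9); side chain C13–C22 (steps 10–15) joined in step 16; deprotection (step 17).
5. Stereochemistry: C10/C11 from Sharpless epoxidation; C8 and C7 relayed in step 6 (inversion at C10, trans ring, anti addition across the 7E alkene); C14 from (S)-epichlorohydrin; Z alkenes from Lindlar reductions, E alkenes from the building blocks and the olefination.

Key step: step 6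

Remark on the chemistry: the homoallyl-to-cyclopropylcarbinyl closure and its capture are taken to be anti across C7=C8 (as in the i-steroid rearrangement); on that basis the (7R,8R) relationship of the target requires the 7E alkene used here.

**Route**

Step 1
Reactants: 1 tert-butyl pent-4-ynoate; 2 (2E)-1,4-dibromobut-2-ene (3 equiv)
Product: 3 tert-butyl (7E)-9-bromonon-7-en-4-ynoate
Conditions: CuBr·SMe2 (10 mol %), K2CO3, n-Bu4NBr, DMF, 0 °C → rt
Reagents that add atoms: none
Why: Copper-catalysed alkynyl–allyl coupling of the copper acetylide formed in situ with a primary allylic bromide should give direct substitution with retention of the E geometry, the excess of the symmetric dibromide suppressing double coupling.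

Step 2
Reactants: 3 tert-butyl (7E)-9-bromonon-7-en-4-ynoate; 4 (2E)-3-(tributylstannyl)prop-2-en-1-ol
Product: 5 tert-butyl (7E,10E)-12-hydroxydodeca-7,10-dien-4-ynoate
Conditions: Pd2(dba)3 (2.5 mol %), AsPh3 (10 mol %), THF, 50 °C
Reagents that add atoms: none
Why: Stille allyl–vinyl coupling through a pi-allyl palladium intermediate should join at the less hindered allyl terminus with retention of both E geometries and needs no base.

Step 3
Reactants: 5 tert-butyl (7E,10E)-12-hydroxydodeca-7,10-dien-4-ynoate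
Product: 6 tert-butyl (4Z,7E,10E)-12-hydroxydodeca-4,7,10-trienoate
Conditions: H2 (1 atm), Pd/CaCO3 poisoned with Pb(OAc)2 (Lindlar catalyst), quinoline, EtOAc, rt
Reagents that add atoms: none
Why: Lindlar semihydrogenation (syn addition of hydrogen on poisoned palladium) should convert only the alkyne into the 4Z alkene and leave the isolated E alkenes and the ester untouched.

Step 4
Reactants: 6 tert-butyl (4Z,7E,10E)-12-hydroxydodeca-4,7,10-trienoate
Product: 7 tert-butyl (4Z,7E)-9-[(2R,3R)-3-(hydroxymethyl)oxiran-2-yl]nona-4,7-dienoate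
Conditions: Ti(OiPr)4 (10 mol %), D-(−)-diethyl tartrate (12 mol %), t-BuOOH, 4 Å molecular sieves, CH2Cl2, −20 °C
Reagents that add atoms: tert-butyl hydroperoxide CC(C)(C)OO
Why: Sharpless asymmetric epoxidation acts only on the allylic alcohol alkene (C10=C11) and with the D-tartrate should deliver oxygen to the face that gives the (2R,3R)-epoxy alcohol, which fixes C10 and C11.

Step 5
Reactants: 7 tert-butyl (4Z,7E)-9-[(2R,3R)-3-(hydroxymethyl)oxiran-2-yl]nona-4,7-dienoate
Product: 8 tert-butyl (4Z,7E)-9-[(2R,3R)-3-({[tert-butyl(dimethyl)silyl]oxy}methyl)oxiran-2-yl]nona-4,7-dienoate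
Conditions: TBSCl, imidazole, CH2Cl2, 0 °C → rt
Reagents that add atoms: tert-butyldimethylsilyl chloride CC(C)(C)[Si](C)(C)Cl
Why: Imidazole-mediated silylation of the primary alcohol runs under conditions too mild for Payne rearrangement and leaves an electron-withdrawing CH2OSi group on C11.

Step 6
Reactants: 8 tert-butyl (4Z,7E)-9-[(2R,3R)-3-({[tert-butyl(dimethyl)silyl]oxy}methyl)oxiran-2-yl]nona-4,7-dienoate
Product: 11 (5Z,8R)-8-[(1R,2R)-2-[(1S)-2-{[tert-butyl(dimethyl)silyl]oxy}-1-hydroxyethyl]cyclopropyl]-3,4,7,8-tetrahydro-2H-oxocin-2-one, via cyclopropylcarbinyl cation 9 (not isolated), via tert-butyl lactonium ion 10 (not isolated)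
Conditions: BF3·OEt2 (0.3 equiv), CH2Cl2 (2 mM), −78 → −30 °C; Et3N, then aq NaHCO3
Reagents that add atoms: none
Why: Proposed new method: BF3 activation of the epoxide lets the homoallylic C7=C8 alkene open it at C10 with inversion (3-exo-tet), which forms the C8–C10 ring bond and a cyclopropylcarbinyl cation at C7; the tert-butyl ester carbonyl oxygen captures this cation (8-exo-trig, counting the delocalised C7–C8 bond) and the tert-butyl lactonium ion loses 2-methylpropene, the freed proton releasing the C11 alkoxide from boron. The closest known reaction types are the i-steroid (homoallyl to cyclopropylcarbinyl) rearrangement and Lewis-acid epoxide-initiated cation–olefin cyclisations terminated by tert-butyl esters or carbonates; closing an eight-membered lactone by such a capture is the new element. C11 keeps the epoxide configuration, C10 is set by inversion at the epoxide carbon, C8 by the trans arrangement of the two ring substituents in the backside-attack transition state, and C7 by anti addition across the 7E alkene (oxygen enters opposite the new C8–C10 bond of the bisected cation), so that the E geometry becomes (7R,8R). The step needs opening at C10 rather than C11, which the inductively deactivating CH2OSi group on C11 and homoallylic participation should secure, and capture of the C7 cation by the carboxyl rather than by the C4=C5 alkene or by loss of a C6 proton; the 4Z alkene folds the chain to bring the carbonyl oxygen over C7, high dilution and low temperature suppress intermolecular paths, and a second homoallyl shift would only trade one secondary cyclopropylcarbinyl cation for another at the cost of a further strained ring.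

Step 7
Reactants: 11 (5Z,8R)-8-[(1R,2R)-2-[(1S)-2-{[tert-butyl(dimethyl)silyl]oxy}-1-hydroxyethyl]cyclopropyl]-3,4,7,8-tetrahydro-2H-oxocin-2-one
Product: 12 (5Z,8R)-8-[(1R,2R)-2-[(1S)-1,2-bis{[tert-butyl(dimethyl)silyl]oxy}ethyl]cyclopropyl]-3,4,7,8-tetrahydro-2H-oxocin-2-one
Conditions: TBSOTf, 2,6-lutidine, CH2Cl2, −78 → 0 °C
Reagents that add atoms: tert-butyldimethylsilyl trifluoromethanesulfonate CC(C)(C)[Si](C)(C)OS(=O)(=O)C(F)(F)F
Why: Silyl triflate silylation with a hindered pyridine base should protect the hindered secondary cyclopropylcarbinol without touching the lactone.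

Step 8
Reactants: 12 (5Z,8R)-8-[(1R,2R)-2-[(1S)-1,2-bis{[tert-butyl(dimethyl)silyl]oxy}ethyl]cyclopropyl]-3,4,7,8-tetrahydro-2H-oxocin-2-one
Product: 13 (5Z,8R)-8-[(1R,2R)-2-[(1S)-1-{[tert-butyl(dimethyl)silyl]oxy}-2-hydroxyethyl]cyclopropyl]-3,4,7,8-tetrahydro-2H-oxocin-2-one
Conditions: HF·pyridine, pyridine, THF, 0 °C
Reagents that add atoms: none
Why: Buffered fluoride desilylation should cleave the unhindered primary silyl ether much faster than the secondary one next to the cyclopropane (steric differentiation of silyl ethers).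

Step 9
Reactants: 13 (5Z,8R)-8-[(1R,2R)-2-[(1S)-1-{[tert-butyl(dimethyl)silyl]oxy}-2-hydroxyethyl]cyclopropyl]-3,4,7,8-tetrahydro-2H-oxocin-2-one
Product: 14 (5Z,8R)-8-[(1R,2R)-2-[(1S)-1-{[tert-butyl(dimethyl)silyl]oxy}-2-oxoethyl]cyclopropyl]-3,4,7,8-tetrahydro-2H-oxocin-2-one
Conditions: Dess–Martin periodinane, NaHCO3, CH2Cl2, 0 °C → rt
Reagents that add atoms: none
Why: Dess–Martin oxidation under buffered neutral conditions should give the alpha-silyloxy aldehyde without epimerisation at C11.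

Step 10
Reactants: 15 1-bromopent-2-yne; 16 ethynylmagnesium bromide
Product: 17 hepta-1,4-diyne
Conditions: CuCl (5 mol %), THF, 0 → 50 °C
Reagents that add atoms: none
Why: Copper-catalysed coupling of an alkynyl Grignard reagent with a propargylic bromide is the standard entry to skipped diynes, and the volatile product is carried on as a solution.

Step 11
Reactants: 17 hepta-1,4-diyne; 18 (S)-2-(chloromethyl)oxirane
Product: 20 (2S)-1-chlorodeca-4,7-diyn-2-ol, via lithium acetylide 19 (not isolated)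
Conditions: n-BuLi, THF, −78 °C; BF3·OEt2; then 18, −78 °C; aq NH4Cl
Reagents that add atoms: none
Why: BF3-assisted opening of the epoxide by the lithium acetylide (Yamaguchi–Hirao alkynylation) occurs only at the unsubstituted carbon at −78 °C, so the stereocentre of the epichlorohydrin is carried unchanged into C14.

Step 12
Reactants: 20 (2S)-1-chlorodeca-4,7-diyn-2-ol
Product: 21 (2S,4Z,7Z)-1-chlorodeca-4,7-dien-2-ol
Conditions: H2 (1 atm), Pd/CaCO3 poisoned with Pb(OAc)2 (Lindlar catalyst), quinoline, EtOAc, rt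
Reagents that add atoms: none
Why: Lindlar semihydrogenation should deliver hydrogen syn to each alkyne and give the skipped (4Z,7Z)-diene, the chlorohydrin being inert.

Step 13
Reactants: 21 (2S,4Z,7Z)-1-chlorodeca-4,7-dien-2-ol
Product: 23 (2S,4Z,7Z)-1-[(1-phenyl-1H-tetrazol-5-yl)sulfanyl]deca-4,7-dien-2-ol, via terminal epoxide 22 (not isolated)
Conditions: 1-phenyl-1H-tetrazole-5-thiol, K2CO3, MeOH, rt → 45 °C
Reagents that add atoms: 1-phenyl-1H-tetrazole-5-thiol Sc1nnnn1-c1ccccc1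
Why: Base closes the chlorohydrin to the terminal epoxide, which the thiolate opens at the primary carbon (SN2), so the carbinol stereocentre is never touched.

Step 14
Reactants: 23 (2S,4Z,7Z)-1-[(1-phenyl-1H-tetrazol-5-yl)sulfanyl]deca-4,7-dien-2-ol
Product: 24 5-{[(2S,4Z,7Z)-2-{[tert-butyl(dimethyl)silyl]oxy}deca-4,7-dien-1-yl]sulfanyl}-1-phenyl-1H-tetrazole
Conditions: TBSCl, imidazole, DMF, rt
Reagents that add atoms: tert-butyldimethylsilyl chloride CC(C)(C)[Si](C)(C)Cl
Why: Standard imidazole-mediated silylation of the secondary alcohol.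

Step 15
Reactants: 24 5-{[(2S,4Z,7Z)-2-{[tert-butyl(dimethyl)silyl]oxy}deca-4,7-dien-1-yl]sulfanyl}-1-phenyl-1H-tetrazole
Product: 25 5-{[(2S,4Z,7Z)-2-{[tert-butyl(dimethyl)silyl]oxy}deca-4,7-dien-1-yl]sulfonyl}-1-phenyl-1H-tetrazole
Conditions: (NH4)6Mo7O24·4H2O (10 mol %), 30% aq H2O2, EtOH, 0 °C → rt
Reagents that add atoms: hydrogen peroxide OO
Why: Molybdate-catalysed peroxide oxidation of the sulfide to the sulfone is chemoselective for sulfur over isolated Z alkenes.

Step 16
Reactants: 25 5-{[(2S,4Z,7Z)-2-{[tert-butyl(dimethyl)silyl]oxy}deca-4,7-dien-1-yl]sulfonyl}-1-phenyl-1H-tetrazole; 14 (5Z,8R)-8-[(1R,2R)-2-[(1S)-1-{[tert-butyl(dimethyl)silyl]oxy}-2-oxoethyl]cyclopropyl]-3,4,7,8-tetrahydro-2H-oxocin-2-one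
Product: 27 (5Z,8R)-8-[(1R,2R)-2-[(1R,2E,4S,6Z,9Z)-1,4-bis{[tert-butyl(dimethyl)silyl]oxy}dodeca-2,6,9-trien-1-yl]cyclopropyl]-3,4,7,8-tetrahydro-2H-oxocin-2-one, via potassium sulfonyl carbanion 26 (not isolated)
Conditions: KN(SiMe3)2, DME, −78 °C; then 14, −78 °C → rt; aq NH4Cl
Reagents that add atoms: none
Why: Julia–Kocienski olefination (addition, Smiles rearrangement, loss of SO2 and tetrazolone) of a 1-phenyltetrazolyl sulfone with an alpha-branched aldehyde is E-selective under these conditions and forms C12=C13 with both carbinol stereocentres already in place.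

Step 17
Reactants: 27 (5Z,8R)-8-[(1R,2R)-2-[(1R,2E,4S,6Z,9Z)-1,4-bis{[tert-butyl(dimethyl)silyl]oxy}dodeca-2,6,9-trien-1-yl]cyclopropyl]-3,4,7,8-tetrahydro-2H-oxocin-2-one
Product: 28 (5Z,8R)-8-[(1R,2R)-2-[(1R,2E,4S,6Z,9Z)-1,4-dihydroxydodeca-2,6,9-trien-1-yl]cyclopropyl]-3,4,7,8-tetrahydro-2H-oxocin-2-one
Conditions: HF·pyridine, pyridine, THF, 0 °C → rt
Reagents that add atoms: none
Why: Buffered fluoride cleavage of both silyl ethers should avoid ionising the allylic and cyclopropylcarbinyl alcohols and leave the lactone closed.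

**Compound list**

1 | tert-butyl pent-4-ynoate | C#CCCC(=O)OC(C)(C)C | starting material
2 | (2E)-1,4-dibromobut-2-ene | BrC/C=C/CBr | starting material
3 | tert-butyl (7E)-9-bromonon-7-en-4-ynoate | CC(C)(C)OC(=O)CCC#CC/C=C/CBr | intermediate
4 | (2E)-3-(tributylstannyl)prop-2-en-1-ol | CCCC[Sn](CCCC)(CCCC)/C=C/CO | starting material
5 | tert-butyl (7E,10E)-12-hydroxydodeca-7,10-dien-4-ynoate | CC(C)(C)OC(=O)CCC#CC/C=C/C/C=C/CO | intermediate
6 | tert-butyl (4Z,7E,10E)-12-hydroxydodeca-4,7,10-trienoate | CC(C)(C)OC(=O)CC/C=C\C/C=C/C/C=C/CO | intermediate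
7 | tert-butyl (4Z,7E)-9-[(2R,3R)-3-(hydroxymethyl)oxiran-2-yl]nona-4,7-dienoate | CC(C)(C)OC(=O)CC/C=C\C/C=C/C[C@H]1O[C@@H]1CO | intermediate
8 | tert-butyl (4Z,7E)-9-[(2R,3R)-3-({[tert-butyl(dimethyl)silyl]oxy}methyl)oxiran-2-yl]nona-4,7-dienoate | CC(C)(C)OC(=O)CC/C=C\C/C=C/C[C@H]1O[C@@H]1CO[Si](C)(C)C(C)(C)C | intermediate
9 | cyclopropylcarbinyl cation: C7 carbenium on the trans-cyclopropane, tert-butyl ester intact, C11 oxygen bound to BF3 (zwitterion, not isolated) | CC(C)(C)OC(=O)CC/C=C\C[CH+][C@@H]1C[C@H]1[C@@H](CO[Si](C)(C)C(C)(C)C)O[B-](F)(F)F | intermediate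
10 | tert-butyl lactonium ion: eight-membered ring closed, carbonyl oxygen still carrying tert-butyl, C11 oxygen bound to BF3 (zwitterion, not isolated) | CC(C)(C)[O+]=C1CC/C=C\C[C@H]([C@@H]2C[C@H]2[C@@H](CO[Si](C)(C)C(C)(C)C)O[B-](F)(F)F)O1 | intermediate
11 | (5Z,8R)-8-[(1R,2R)-2-[(1S)-2-{[tert-butyl(dimethyl)silyl]oxy}-1-hydroxyethyl]cyclopropyl]-3,4,7,8-tetrahydro-2H-oxocin-2-one | CC(C)(C)[Si](C)(C)OC[C@@H](O)[C@@H]1C[C@H]1[C@H]1C/C=C\CCC(=O)O1 | intermediate
12 | (5Z,8R)-8-[(1R,2R)-2-[(1S)-1,2-bis{[tert-butyl(dimethyl)silyl]oxy}ethyl]cyclopropyl]-3,4,7,8-tetrahydro-2H-oxocin-2-one | CC(C)(C)[Si](C)(C)OC[C@@H](O[Si](C)(C)C(C)(C)C)[C@@H]1C[C@H]1[C@H]1C/C=C\CCC(=O)O1 | intermediate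
13 | (5Z,8R)-8-[(1R,2R)-2-[(1S)-1-{[tert-butyl(dimethyl)silyl]oxy}-2-hydroxyethyl]cyclopropyl]-3,4,7,8-tetrahydro-2H-oxocin-2-one | OC[C@@H](O[Si](C)(C)C(C)(C)C)[C@@H]1C[C@H]1[C@H]1C/C=C\CCC(=O)O1 | intermediate
14 | (5Z,8R)-8-[(1R,2R)-2-[(1S)-1-{[tert-butyl(dimethyl)silyl]oxy}-2-oxoethyl]cyclopropyl]-3,4,7,8-tetrahydro-2H-oxocin-2-one | O=C[C@@H](O[Si](C)(C)C(C)(C)C)[C@@H]1C[C@H]1[C@H]1C/C=C\CCC(=O)O1 | intermediate
15 | 1-bromopent-2-yne | CCC#CCBr | starting material
16 | ethynylmagnesium bromide | C#C[Mg]Br | starting material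
17 | hepta-1,4-diyne | CCC#CCC#C | intermediate
18 | (S)-2-(chloromethyl)oxirane, (S)-epichlorohydrin | ClC[C@@H]1CO1 | starting material
19 | 1-lithiohepta-1,4-diyne (lithium acetylide, not isolated) | CCC#CCC#C[Li] | intermediate
20 | (2S)-1-chlorodeca-4,7-diyn-2-ol | CCC#CCC#CC[C@H](O)CCl | intermediate
21 | (2S,4Z,7Z)-1-chlorodeca-4,7-dien-2-ol | CC/C=C\C/C=C\C[C@H](O)CCl | intermediate
22 | (2S)-2-[(2Z,5Z)-octa-2,5-dien-1-yl]oxirane (not isolated) | CC/C=C\C/C=C\C[C@H]1CO1 | intermediate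
23 | (2S,4Z,7Z)-1-[(1-phenyl-1H-tetrazol-5-yl)sulfanyl]deca-4,7-dien-2-ol | CC/C=C\C/C=C\C[C@H](O)CSc1nnnn1-c1ccccc1 | intermediate
24 | 5-{[(2S,4Z,7Z)-2-{[tert-butyl(dimethyl)silyl]oxy}deca-4,7-dien-1-yl]sulfanyl}-1-phenyl-1H-tetrazole | CC/C=C\C/C=C\C[C@H](O[Si](C)(C)C(C)(C)C)CSc1nnnn1-c1ccccc1 | intermediate
25 | 5-{[(2S,4Z,7Z)-2-{[tert-butyl(dimethyl)silyl]oxy}deca-4,7-dien-1-yl]sulfonyl}-1-phenyl-1H-tetrazole | CC/C=C\C/C=C\C[C@H](O[Si](C)(C)C(C)(C)C)CS(=O)(=O)c1nnnn1-c1ccccc1 | intermediate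
26 | potassium salt of 25 deprotonated at the carbon next to sulfur (not isolated) | CC/C=C\C/C=C\C[C@H](O[Si](C)(C)C(C)(C)C)[CH-]S(=O)(=O)c1nnnn1-c1ccccc1.[K+] | intermediate
27 | (5Z,8R)-8-[(1R,2R)-2-[(1R,2E,4S,6Z,9Z)-1,4-bis{[tert-butyl(dimethyl)silyl]oxy}dodeca-2,6,9-trien-1-yl]cyclopropyl]-3,4,7,8-tetrahydro-2H-oxocin-2-one | CC/C=C\C/C=C\C[C@H](O[Si](C)(C)C(C)(C)C)/C=C/[C@@H](O[Si](C)(C)C(C)(C)C)[C@@H]1C[C@H]1[C@H]1C/C=C\CCC(=O)O1 | intermediate
28 | (5Z,8R)-8-[(1R,2R)-2-[(1R,2E,4S,6Z,9Z)-1,4-dihydroxydodeca-2,6,9-trien-1-yl]cyclopropyl]-3,4,7,8-tetrahydro-2H-oxocin-2-one | CC/C=C\C/C=C\C[C@H](O)/C=C/[C@@H](O)[C@@H]1C[C@H]1[C@H]1C/C=C\CCC(=O)O1 | target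

**Step count**

Total steps: 17. Longest linear sequence: 11 (steps 1–9, 16, 17); the side-chain branch is steps 10–15.

**Steps most likely to fail**

1. Step 6 (proposed new method). The C7 cation may be taken by the neighbouring C4=C5 alkene (a second homoallyl shift, then five-membered lactone) or lose a C6 proton before the eight-membered ring can close. The activated epoxide may also rearrange by hydride shift, and the cyclopropylcarbinyl lactone may re-ionise under the Lewis acid.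

   Fallback with known chemistry only; it sets out from 1 and comes back at 12. The cyclopropane is made by reagent-controlled Simmons–Smith chemistry and the lactone is closed by ring-closing metathesis. Compound 1 is semihydrogenated (H2, Pd/CaCO3 poisoned with Pb(OAc)2, quinoline) to tert-butyl pent-4-enoate F1 and unmasked with CF3CO2H to pent-4-enoic acid F2. In parallel, commercial ethyl (2E)-3-[(4S)-2,2-dimethyl-1,3-dioxolan-4-yl]prop-2-enoate is reduced with i-Bu2AlH to (2E)-3-[(4S)-2,2-dimethyl-1,3-dioxolan-4-yl]prop-2-en-1-ol F3. Charette asymmetric cyclopropanation (Zn(CH2I)2, the (S,S)-tartramide-derived butyl dioxaborolane) should give [(1R,2R)-2-[(4S)-2,2-dimethyl-1,3-dioxolan-4-yl]cyclopropyl]methanol F4. Dess–Martin oxidation gives (1R,2R)-2-[(4S)-2,2-dimethyl-1,3-dioxolan-4-yl]cyclopropane-1-carbaldehyde F5. Brown allylation with (+)-B-allyldiisopinocampheylborane should give (1R)-1-[(1R,2R)-2-[(4S)-2,2-dimethyl-1,3-dioxolan-4-yl]cyclopropyl]but-3-en-1-ol F6, which sets C7. Steglich esterification of F6 with F2 gives (1R)-1-[(1R,2R)-2-[(4S)-2,2-dimethyl-1,3-dioxolan-4-yl]cyclopropyl]but-3-en-1-yl pent-4-enoate F7. Ring-closing metathesis (second-generation Grubbs catalyst, CH2Cl2, 1 mM, reflux) gives (5Z,8R)-8-[(1R,2R)-2-[(4S)-2,2-dimethyl-1,3-dioxolan-4-yl]cyclopropyl]-3,4,7,8-tetrahydro-2H-oxocin-2-one F8, the ring size enforcing the Z alkene. Aqueous acetic acid removes the acetonide to give (5Z,8R)-8-[(1R,2R)-2-[(1S)-1,2-dihydroxyethyl]cyclopropyl]-3,4,7,8-tetrahydro-2H-oxocin-2-one F9, and TBSOTf/2,6-lutidine converts F9 into 12.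

2. Step 16. The metalated beta-silyloxy sulfone may eliminate silanolate or self-condense before it adds to the aldehyde, the base may enolise the aldehyde or the lactone, and E selectivity may be incomplete.

   Fallback: it sets out from 14 (with a partner made from 21) and comes back at 28. The alkene is made by phosphonate olefination and C14 by reagent-controlled ketone reduction. Chlorohydrin 21 is closed (K2CO3, MeOH) to epoxide 22, here isolated, and opened with LiP(O)(OMe)2/BF3·OEt2 to dimethyl [(2S,4Z,7Z)-2-hydroxydeca-4,7-dien-1-yl]phosphonate F10. Dess–Martin oxidation gives dimethyl [(4Z,7Z)-2-oxodeca-4,7-dien-1-yl]phosphonate F11. Horner–Wadsworth–Emmons reaction of F11 with 14 (LiCl, i-Pr2NEt, MeCN) should give (5Z,8R)-8-[(1R,2R)-2-[(1R,2E,6Z,9Z)-1-{[tert-butyl(dimethyl)silyl]oxy}-4-oxododeca-2,6,9-trien-1-yl]cyclopropyl]-3,4,7,8-tetrahydro-2H-oxocin-2-one F12. Reduction with (R)-2-methyl-CBS-oxazaborolidine and catecholborane (toluene, −78 °C) should give (5Z,8R)-8-[(1R,2R)-2-[(1R,2E,4S,6Z,9Z)-1-{[tert-butyl(dimethyl)silyl]oxy}-4-hydroxydodeca-2,6,9-trien-1-yl]cyclopropyl]-3,4,7,8-tetrahydro-2H-oxocin-2-one F13. HF·pyridine then gives 28.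

3. Step 2. The pi-allyl palladium intermediate may isomerise (branched coupling, E/Z scrambling) or undergo beta-hydride elimination to a conjugated dienyne before the vinyl group is transferred.

   Fallback: it sets out from 3 and comes back at 5. The E-allylic alcohol is made from an alkyne instead of being carried in by a vinyl metal. Compound 3 is coupled with prop-2-yn-1-ol under the conditions of step 1 to give tert-butyl (7E)-12-hydroxydodec-7-ene-4,10-diynoate F14. Hydroxyl-assisted trans reduction with CrSO4 (divalent chromium) in DMF/H2O should reduce only the propargylic alkyne and give 5.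

Further compounds
F1 | step 6 | tert-butyl pent-4-enoate | C=CCCC(=O)OC(C)(C)C
F2 | step 6 | pent-4-enoic acid | C=CCCC(=O)O
F3 | step 6 | (2E)-3-[(4S)-2,2-dimethyl-1,3-dioxolan-4-yl]prop-2-en-1-ol | C1OC(C)(C)O[C@H]1/C=C/CO
F4 | step 6 | [(1R,2R)-2-[(4S)-2,2-dimethyl-1,3-dioxolan-4-yl]cyclopropyl]methanol | C1OC(C)(C)O[C@H]1[C@@H]2C[C@H]2CO
F5 | step 6 | (1R,2R)-2-[(4S)-2,2-dimethyl-1,3-dioxolan-4-yl]cyclopropane-1-carbaldehyde | C1OC(C)(C)O[C@H]1[C@@H]2C[C@H]2C=O
F6 | step 6 | (1R)-1-[(1R,2R)-2-[(4S)-2,2-dimethyl-1,3-dioxolan-4-yl]cyclopropyl]but-3-en-1-ol | C1OC(C)(C)O[C@H]1[C@@H]2C[C@H]2[C@H](O)CC=C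
F7 | step 6 | (1R)-1-[(1R,2R)-2-[(4S)-2,2-dimethyl-1,3-dioxolan-4-yl]cyclopropyl]but-3-en-1-yl pent-4-enoate | C1OC(C)(C)O[C@H]1[C@@H]2C[C@H]2[C@H](OC(=O)CCC=C)CC=C
F8 | step 6 | (5Z,8R)-8-[(1R,2R)-2-[(4S)-2,2-dimethyl-1,3-dioxolan-4-yl]cyclopropyl]-3,4,7,8-tetrahydro-2H-oxocin-2-one | C1OC(C)(C)O[C@H]1[C@@H]2C[C@H]2[C@H]3C/C=C\CCC(=O)O3
F9 | step 6 | (5Z,8R)-8-[(1R,2R)-2-[(1S)-1,2-dihydroxyethyl]cyclopropyl]-3,4,7,8-tetrahydro-2H-oxocin-2-one | OC[C@@H](O)[C@@H]1C[C@H]1[C@H]1C/C=C\CCC(=O)O1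
F10 | step 16 | dimethyl [(2S,4Z,7Z)-2-hydroxydeca-4,7-dien-1-yl]phosphonate | CC/C=C\C/C=C\C[C@H](O)CP(=O)(OC)OC
F11 | step 16 | dimethyl [(4Z,7Z)-2-oxodeca-4,7-dien-1-yl]phosphonate | CC/C=C\C/C=C\CC(=O)CP(=O)(OC)OC
F12 | step 16 | (5Z,8R)-8-[(1R,2R)-2-[(1R,2E,6Z,9Z)-1-{[tert-butyl(dimethyl)silyl]oxy}-4-oxododeca-2,6,9-trien-1-yl]cyclopropyl]-3,4,7,8-tetrahydro-2H-oxocin-2-one | CC/C=C\C/C=C\CC(=O)/C=C/[C@@H](O[Si](C)(C)C(C)(C)C)[C@@H]1C[C@H]1[C@H]1C/C=C\CCC(=O)O1
F13 | step 16 | (5Z,8R)-8-[(1R,2R)-2-[(1R,2E,4S,6Z,9Z)-1-{[tert-butyl(dimethyl)silyl]oxy}-4-hydroxydodeca-2,6,9-trien-1-yl]cyclopropyl]-3,4,7,8-tetrahydro-2H-oxocin-2-one | CC/C=C\C/C=C\C[C@H](O)/C=C/[C@@H](O[Si](C)(C)C(C)(C)C)[C@@H]1C[C@H]1[C@H]1C/C=C\CCC(=O)O1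
F14 | step 2 | tert-butyl (7E)-12-hydroxydodec-7-ene-4,10-diynoate | CC(C)(C)OC(=O)CCC#CC/C=C/CC#CCO
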